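The target is the 4'-O-methyl ether of robustaflavone, and everything rests on cutting its C3'–C6'' biaryl bond. C3' lies ortho to O4' on ring B of the methoxyflavone unit and C6'' lies ortho to O5'' on ring A of the apigenin unit, so a di-tert-butylsilylene bridge between these two oxygens lets an arylpalladium centre at C3' reach C6''–H and nothing else. One tethered C–H arylation should therefore make the bond with site control and leave O4' and O5'' as the only non-benzylated oxygens. Its precursor is a bis(aryloxy)silane linking a 3'-bromo-4'-oxyflavone to the 5-oxygen of 7,4'-di-O-benzylapigenin.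

Key step: step 6

Assumption: the C3'–C6'' axis carries only three small ortho substituents and is taken to rotate freely, so the target is treated as achiral and no atropisomer control is planned.

Step 1
Reactants: 1 apigenin
Product: 2 7-(benzyloxy)-2-[4-(benzyloxy)phenyl]-5-hydroxy-4H-chromen-4-one (7,4'-di-O-benzylapigenin)
Conditions: BnBr (2.2 equiv), K2CO3, DMF, rt → 50 °C
Reagents that add atoms: benzyl bromide, BrCc1ccccc1
Why: Williamson etherification should alkylate the acidic 7- and 4'-hydroxyls, while the 5-hydroxyl, hydrogen-bonded to the C4 carbonyl, stays free as the later anchor for silicon.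

Step 2
Reactants: 3 3-bromo-4-hydroxybenzaldehyde
Product: 4 3-bromo-4-(methoxymethoxy)benzaldehyde
Conditions: MOMCl, iPr2NEt, CH2Cl2, 0 °C → rt
Reagents that add atoms: chloromethyl methyl ether, COCCl
Why: O-alkylation of the phenol to a base-stable MOM acetal keeps the aldehyde electrophilic in the aldol step, which a free phenoxide would deactivate.

Step 3
Reactants: 4 3-bromo-4-(methoxymethoxy)benzaldehyde; 5 1-[2,4-bis(benzyloxy)-6-hydroxyphenyl]ethanone
Product: 6 (E)-1-[2,4-bis(benzyloxy)-6-hydroxyphenyl]-3-[3-bromo-4-(methoxymethoxy)phenyl]prop-2-en-1-one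
Conditions: KOH, EtOH/THF, rt
Reagents that add atoms: none
Why: Claisen–Schmidt condensation of the methyl ketone enolate with the non-enolisable aldehyde, followed by E1cB dehydration, should give the conjugated enone as the thermodynamically preferred E isomer.

Step 4
Reactants: 6 the (E)-chalcone
Product: 8 5,7-bis(benzyloxy)-2-(3-bromo-4-hydroxyphenyl)-4H-chromen-4-one, via MOM-protected bromoflavone 7 (not isolated)
Conditions: I2 (10 mol %), DMSO, 120 °C; then crude 7, HCl (3 M in MeOH)/THF, 50 °C
Reagents that add atoms: none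
Why: Iodine-catalysed oxidative cyclisation of a 2'-hydroxychalcone (oxa-Michael closure, α-iodination, loss of HI, DMSO as terminal oxidant) should build the flavone, and acid-catalysed acetal methanolysis then frees the 4'-hydroxyl without touching the benzyl ethers or the aryl bromide.

Step 5
Reactants: 8 5,7-bis(benzyloxy)-2-(3-bromo-4-hydroxyphenyl)-4H-chromen-4-one; 9 di-tert-butylsilyl bis(trifluoromethanesulfonate); 2 7,4'-di-O-benzylapigenin
Product: 11 7-(benzyloxy)-2-[4-(benzyloxy)phenyl]-5-({[4-(5,7-bis(benzyloxy)-4-oxo-4H-chromen-2-yl)-2-bromophenoxy]di-tert-butylsilyl}oxy)-4H-chromen-4-one, via aryloxysilyl triflate 10 (not isolated)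
Conditions: 8 added to 9 (1.1 equiv), 2,6-lutidine, CH2Cl2, −78 → 0 °C; then 2, DBU, DMAP (cat.), 0 → 40 °C
Reagents that add atoms: none
Why: Sequential nucleophilic substitution at silicon (mixed silyl ether formation): under inverse addition the acidic, unhindered 4'-phenol should displace only one triflate because the resulting aryloxysilyl triflate is much more crowded, and the amidine base then drives the weakly nucleophilic, chelated 5-hydroxyl of 2 onto that triflate.

Step 6
Reactants: 11 the bis(aryloxy)di-tert-butylsilane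
Product: 12 silylene-bridged 3',6''-biflavone: a 6,6-di-tert-butyldibenzo[d,f][1,3,2]dioxasilepine in which C3' of the 5,7-bis(benzyloxy)flavone unit is bonded to C6'' of the 7'',4'''-di-O-benzylapigenin unit and O4' and O5'' are joined through silicon
Conditions: Pd(OAc)2 (10 mol %), PCy3·HBF4 (20 mol %), Cs2CO3 (2.5 equiv), PivOH (30 mol %), p-xylene, 130 °C
Reagents that add atoms: none
Why: Oxidative addition of zerovalent palladium, formed in the flask, to the C3'–Br bond should give a divalent arylpalladium bromide that the O4'–Si–O5'' tether parks above C6''–H, and pivalate-assisted concerted metalation–deprotonation then cleaves that C–H bond. Reductive elimination from the resulting eight-membered diarylpalladacycle forms the C3'–C6'' bond and thereby closes the seven-membered dioxasilepine ring (closure by biaryl C–C bond formation within the tether). The closest known reaction type is the silicon-tethered palladium-catalysed intramolecular direct arylation of bis(aryloxy)di-tert-butylsilanes, which delivers silylene-protected unsymmetrical 2,2'-biphenols. No stereocentre is created; the twisted biaryl of 12 is racemic and its axis becomes freely rotating once the bridge is removed. The step needs selectivity for C6'' over C8'', over ring A of the bromoflavone unit and over the benzyl rings, and the short bridge secures it because only the carbon ortho to O5'' is within reach. That C–H bond lies between two oxygens and is the most acidic on the ring, and the benzyl ethers are inert to carbonate at this temperature.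

Step 7
Reactants: 12 the silylene-bridged biflavone
Product: 13 5,7,7'',4'''-tetra-O-benzylrobustaflavone (4'- and 5''-hydroxyls free)
Conditions: Bu4NF (2.5 equiv), AcOH (2.5 equiv), THF, 0 °C → rt
Reagents that add atoms: none
Why: Fluoride-induced desilylation should cleave both aryl Si–O bonds, driven by the strong Si–F bond and the good phenoxide leaving groups, while the acetic acid buffer protects the chromones and the benzyl ethers are unaffected.

Step 8
Reactants: 13 the 4',5''-diol
Product: 14 5,7,7'',4'''-tetra-O-benzyl-4'-O-methylrobustaflavone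
Conditions: MeI (1.2 equiv), K2CO3 (1.5 equiv), acetone, rt → 40 °C
Reagents that add atoms: iodomethane, CI
Why: Chemoselective Williamson methylation should take place only at the free, acidic 4'-phenol, because the 5''-hydroxyl is locked in a hydrogen bond to the C4'' carbonyl and is shielded by the adjacent aryl ring.

Step 9
Reactants: 14 the tetrabenzyl methyl ether
Product: 15 6-[5-(5,7-dihydroxy-4-oxo-4H-chromen-2-yl)-2-methoxyphenyl]-5,7-dihydroxy-2-(4-hydroxyphenyl)-4H-chromen-4-one (robustaflavone 4'-O-methyl ether, the target)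
Conditions: H2 (1 atm), Pd/C (10 wt %), THF/MeOH, rt
Reagents that add atoms: none
Why: Catalytic hydrogenolysis should cleave the four benzyl aryl ethers under conditions that leave the aryl methyl ether and the chromone double bonds intact.

Compound list
1 | apigenin | O=c1cc(-c2ccc(O)cc2)oc2cc(O)cc(O)c12 | starting material
2 | 7-(benzyloxy)-2-[4-(benzyloxy)phenyl]-5-hydroxy-4H-chromen-4-one (7,4'-di-O-benzylapigenin) | O=c1cc(-c2ccc(OCc3ccccc3)cc2)oc2cc(OCc3ccccc3)cc(O)c12 | intermediate
3 | 3-bromo-4-hydroxybenzaldehyde | O=Cc1ccc(O)c(Br)c1 | starting material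
4 | 3-bromo-4-(methoxymethoxy)benzaldehyde | COCOc1ccc(C=O)cc1Br | intermediate
5 | 1-[2,4-bis(benzyloxy)-6-hydroxyphenyl]ethanone | CC(=O)c1c(O)cc(OCc2ccccc2)cc1OCc1ccccc1 | starting material
6 | (E)-1-[2,4-bis(benzyloxy)-6-hydroxyphenyl]-3-[3-bromo-4-(methoxymethoxy)phenyl]prop-2-en-1-one | COCOc1ccc(/C=C/C(=O)c2c(O)cc(OCc3ccccc3)cc2OCc2ccccc2)cc1Br | intermediate
7 | 5,7-bis(benzyloxy)-2-[3-bromo-4-(methoxymethoxy)phenyl]-4H-chromen-4-one | COCOc1ccc(-c2cc(=O)c3c(OCc4ccccc4)cc(OCc4ccccc4)cc3o2)cc1Br | intermediate
8 | 5,7-bis(benzyloxy)-2-(3-bromo-4-hydroxyphenyl)-4H-chromen-4-one | Oc1ccc(-c2cc(=O)c3c(OCc4ccccc4)cc(OCc4ccccc4)cc3o2)cc1Br | intermediate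
9 | di-tert-butylsilyl bis(trifluoromethanesulfonate) | CC(C)(C)[Si](OS(=O)(=O)C(F)(F)F)(OS(=O)(=O)C(F)(F)F)C(C)(C)C | starting material
10 | [4-(5,7-bis(benzyloxy)-4-oxo-4H-chromen-2-yl)-2-bromophenoxy]di-tert-butylsilyl trifluoromethanesulfonate | CC(C)(C)[Si](Oc1ccc(-c2cc(=O)c3c(OCc4ccccc4)cc(OCc4ccccc4)cc3o2)cc1Br)(OS(=O)(=O)C(F)(F)F)C(C)(C)C | intermediate
11 | 7-(benzyloxy)-2-[4-(benzyloxy)phenyl]-5-({[4-(5,7-bis(benzyloxy)-4-oxo-4H-chromen-2-yl)-2-bromophenoxy]di-tert-butylsilyl}oxy)-4H-chromen-4-one | CC(C)(C)[Si](Oc1ccc(-c2cc(=O)c3c(OCc4ccccc4)cc(OCc4ccccc4)cc3o2)cc1Br)(Oc1cc(OCc2ccccc2)cc2oc(-c3ccc(OCc4ccccc4)cc3)cc(=O)c12)C(C)(C)C | intermediate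
12 | silylene-bridged 3',6''-biflavone (6,6-di-tert-butyldibenzo[d,f][1,3,2]dioxasilepine bridging O4' and O5'', four benzyl ethers) | CC(C)(C)[Si]1(C(C)(C)C)Oc2ccc(-c3cc(=O)c4c(OCc5ccccc5)cc(OCc5ccccc5)cc4o3)cc2-c2c(OCc3ccccc3)cc3oc(-c4ccc(OCc5ccccc5)cc4)cc(=O)c3c2O1 | intermediate
13 | 5,7,7'',4'''-tetra-O-benzylrobustaflavone | Oc1ccc(-c2cc(=O)c3c(OCc4ccccc4)cc(OCc4ccccc4)cc3o2)cc1-c1c(OCc2ccccc2)cc2oc(-c3ccc(OCc4ccccc4)cc3)cc(=O)c2c1O | intermediate
14 | 5,7,7'',4'''-tetra-O-benzyl-4'-O-methylrobustaflavone | COc1ccc(-c2cc(=O)c3c(OCc4ccccc4)cc(OCc4ccccc4)cc3o2)cc1-c1c(OCc2ccccc2)cc2oc(-c3ccc(OCc4ccccc4)cc3)cc(=O)c2c1O | intermediate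
15 | robustaflavone 4'-O-methyl ether, 6-[5-(5,7-dihydroxy-4-oxo-4H-chromen-2-yl)-2-methoxyphenyl]-5,7-dihydroxy-2-(4-hydroxyphenyl)-4H-chromen-4-one | COc1ccc(-c2cc(=O)c3c(O)cc(O)cc3o2)cc1-c1c(O)cc2oc(-c3ccc(O)cc3)cc(=O)c2c1O | target

Total steps: 9. Longest linear sequence: 8 steps (steps 2 to 9, from 3-bromo-4-hydroxybenzaldehyde); step 1 is a one-step side branch.

Steps most likely to fail

1. Step 6. The arylpalladium intermediate may be reduced (protodebromination) faster than it metalates the crowded C6''–H between O5'' and O7'', or hot carbonate may cleave the Si–O5'' bond before ring closure. The fallback gives up the tether for a cross-coupling and sets out from 8 and 2. Compound 8 is methylated (MeI, K2CO3, acetone) to 5,7-bis(benzyloxy)-2-(3-bromo-4-methoxyphenyl)-4H-chromen-4-one F1. Miyaura borylation of F1 (bis(pinacolato)diboron, PdCl2(dppf), KOAc, dioxane, 90 °C) should give the 3'-pinacolboronate F2. In parallel, 2 is iodinated ortho to its free 5-hydroxyl with benzyltrimethylammonium dichloroiodate and CaCO3 in CH2Cl2/MeOH to give 7-(benzyloxy)-2-[4-(benzyloxy)phenyl]-5-hydroxy-6-iodo-4H-chromen-4-one F3. Suzuki–Miyaura coupling of F2 with F3 (Pd(OAc)2, SPhos, K3PO4, dioxane/water, 90 °C) should form the C3'–C6'' bond and come back to the route at 14, which is debenzylated as in step 9.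

2. Step 5. The second substitution at the crowded silicon by the chelated 5-hydroxyl may be slow, so that the silyl triflate hydrolyses or scrambles to a symmetrical bis(aryloxy)silane. The fallback reverses the order and uses a hydrosilane, so the least reactive oxygen meets the least hindered silicon electrophile; it sets out from 2. Silylation of 2 with di-tert-butylchlorosilane (imidazole, DMAP, DMF, 50 °C) should give the isolable 7-(benzyloxy)-2-[4-(benzyloxy)phenyl]-5-[(di-tert-butylsilyl)oxy]-4H-chromen-4-one F4. Bromination of its Si–H bond with N-bromosuccinimide (1.0 equiv, CH2Cl2, 0 °C) generates the bromosilane F5, which is not isolated. Addition of the acidic, unhindered phenol 8 with imidazole in DMF should then close the mixed bis(aryloxy)silane and come back to the route at 11.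

3. Step 4. The chelation-activated 5-O-benzyl group may be lost to HI or methanolic HCl, or ring A may be iodinated, during the oxidative cyclisation and deprotection. The fallback separates ring closure from dehydrogenation, avoids iodine, and sets out from 6. Oxa-Michael cyclisation (NaOAc, EtOH, reflux) should give racemic 5,7-bis(benzyloxy)-2-[3-bromo-4-(methoxymethoxy)phenyl]chroman-4-one F6. Dehydrogenation of F6 with DDQ in dioxane at reflux comes back to the route at 7, which is then isolated and converted into 8 by the brief acid methanolysis of step 4, run at lower temperature.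

Further compounds
F1 | step 6 | 5,7-bis(benzyloxy)-2-(3-bromo-4-methoxyphenyl)-4H-chromen-4-one | COc1ccc(-c2cc(=O)c3c(OCc4ccccc4)cc(OCc4ccccc4)cc3o2)cc1Br
F2 | step 6 | 5,7-bis(benzyloxy)-2-[4-methoxy-3-(4,4,5,5-tetramethyl-1,3,2-dioxaborolan-2-yl)phenyl]-4H-chromen-4-one | COc1ccc(-c2cc(=O)c3c(OCc4ccccc4)cc(OCc4ccccc4)cc3o2)cc1B1OC(C)(C)C(C)(C)O1
F3 | step 6 | 7-(benzyloxy)-2-[4-(benzyloxy)phenyl]-5-hydroxy-6-iodo-4H-chromen-4-one | O=c1cc(-c2ccc(OCc3ccccc3)cc2)oc2cc(OCc3ccccc3)c(I)c(O)c12
F4 | step 5 | 7-(benzyloxy)-2-[4-(benzyloxy)phenyl]-5-[(di-tert-butylsilyl)oxy]-4H-chromen-4-one | CC(C)(C)[SiH](Oc1cc(OCc2ccccc2)cc2oc(-c3ccc(OCc4ccccc4)cc3)cc(=O)c12)C(C)(C)C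
F5 | step 5 | 7-(benzyloxy)-2-[4-(benzyloxy)phenyl]-5-{[bromodi(tert-butyl)silyl]oxy}-4H-chromen-4-one | CC(C)(C)[Si](Br)(Oc1cc(OCc2ccccc2)cc2oc(-c3ccc(OCc4ccccc4)cc3)cc(=O)c12)C(C)(C)C
F6 | step 4 | racemic 5,7-bis(benzyloxy)-2-[3-bromo-4-(methoxymethoxy)phenyl]chroman-4-one | COCOc1ccc(C2CC(=O)c3c(OCc4ccccc4)cc(OCc4ccccc4)cc3O2)cc1Br
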